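The numbers in the tables stem from a simulated flask with constants of no real substance; the scatter is artificial.

The time of reading was my first concern. The alpha run is this very flask, and its Ly.Qa read 30.1% at 0.667 min and 29.8% at 5.00 min.

| flask | Ly | Qa | remark | time |
|---|---|---|---|---|
| alpha | 0.50 mM | 1.5 equiv | the very flask that is asked about, followed so far |  |
| theta | 0.25 mM | 1.5 equiv | run made earlier |  |
| flask | 0.50 mM | 1.50 equiv |  | 12 min |

| run | time / min | Ly.Qa / % | Ve / % |
|---|---|---|---|
| alpha | 0.667 | 30.1 | 14.3 |
| alpha | 1.50 | 30.3 | 13.0 |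
| alpha | 3.00 | 30.3 | 13.5 |
| alpha | 5.00 | 29.8 | 13.6 |
| theta | 2.00 | 20.9 | 9.4 |
| theta | 4.00 | 20.9 | 9.6 |
| theta | 6.00 | 20.3 | 9.3 |
| theta | 8.00 | 20.9 | 9.0 |

(each reading ± 0.3 percentage points)

- the analysis behind the earlier runs scatters by 0.3 percentage points, standard deviation
- a reading or a percentage of Ly.Qa counts all its forms, free or not
- the reaction counts as stopped when no species that holds the Ly changes by six tenths of a point or more over the second half of the time

- the state of affairs at 12 min: stopped, and by what, or still going (it is still moving / Qa has run out first / all of Ly has reacted / forward and back rates have come level)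
- how much Ly.Qa there is at 12 min, in percent of the Ly charged
- how much Ve there is at 12 min, in percent of the Ly charged

So I kept books on Ly, the limiting reagent, and on Qa. I averaged the alpha readings and booked one Qa to each product.

Ly.Qa: 0.151 mM

Ve: 0.0680 mM

Ly left: 0.281 mM

Qa not in a product: 0.531 mM

Ly.Qa / (Ly left × Qa not in a product) = 1.01 /mM

Where forward and back rates are level, dividing one by the other removes time. What remains is this level quotient, an equilibrium constant as far as my books could show. Ve per Ly.Qa read 0.451.

The theta run was more dilute. Its books gave Ly.Qa 0.0519 mM and Ve 0.0233 mM, so the quotient read 0.990 /mM.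

My forecast was forward and back rates have come level, with Ly.Qa 30.1% and Ve 13.6%, since “Nothing drifts”.

The flask gave forward and back rates have come level, with Ly.Qa 30.0% and Ve 13.5%.

    Ly + Qa ⇌ Ly.Qa (K = 2200 /M, k = 620 /M/s)
    Qa ⇌ Ty (K = 1.20, k = 0.910 /s)
    Ly.Qa ⇌ Ve (K = 0.450, k = 0.420 /s)
    Zo ⇌ Ly.Qa, rate k4*(cs4 - [Ly.Qa]) while solid is left; crystals form when [Ly.Qa] > cs4 (solubility = 0.410 mM, k = 1.10 /s)

On these amounts the quotient came to 1.00 /mM, and the Qa entry split into Qa 0.242 mM and Ty 0.290 mM. Reading as late as 120 min changed nothing in Ly.Qa. The forecast rests mainly on the way back from Ve to Ly.Qa. The run without that way back turned the answer on ends and took Ve from 13.5% to 100%.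

In a neighbour flask with 0.380 equiv of Qa, the other charges and the time held, the quotient and the Ve ratio gave Ly.Qa 10.1% and Ve 4.54%. The computed neighbour flask gave 10.0% and 4.51%.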